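Its constants come from no measurement; the rest is arithmetic.

Count X as you watch: in this closed flask each X marks one D lost, so [X] = [L] + [E.L] at every moment.

    E + L ⇌ E.L (K1 = 1.1 M⁻¹, k1 = 8.4 M⁻¹ s⁻¹)
    D ⇌ L + X (K2 = 5.6 × 10⁻⁴ M, k2 = 0.0029 s⁻¹)

D 0.20 M; E 0.190 M; time 12 h

- why nothing more happens at 12 h, or that something still does (it is still moving / E has run out first / forward and back rates have come level / all of D has reacted)
- share of the D used up at 12 h
- L at 12 h, in percent of the D charged

- the reaction counts as stopped when no species that holds the D changes by six tenths of a point or more over the second half of the time
- run time (flask): 12 h

Reckon the stopping point from that balance. Hold [E] at its charge, so that at equilibrium [E.L]/[L] is g = 0.21, the binding constant times [E], and [X] = (1 + g)[L]. Let x be the share of D used. The dissociation equilibrium then reads x·x/(1 − x) = N, and N = 0.00339 is the dissociation constant, widened by (1 + g), per charge of D. For N far below 1, x goes as the root of N; for N far above it, x tends to 1. The quadratic joins these ends: my reckoning gives x = 5.65% and, dividing by (1 + g), L at 4.67% of the D charged.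

Now test whether one number is enough. N holds [E] fixed, but E.L takes 0.00195 M, far less than the 0.190 M of E, so that costs little. N tells no time, so compare: the half-life of D, counting its forward rate and not the way back, is 0.066 h, shorter than the 12 h run, so expect level rates.

The forecast gives 5.65% used and L at 4.68%, a hair above my figure for L, and says forward and back rates have come level, since “Both steps relax within minutes at most”.

The flask gives 5.65% used and L at 4.68%, and the verdict at that time is: forward and back rates have come level; its shares moved 0 percentage points over the second half. Now take the neighbour flask charged with 0.050 M of D and the same E. The charge of D stands in the denominator of N, so N grows to 0.0135, and the same quadratic gives x = 11.0%, nearly twice the first flask's, with L at 9.08%. That neighbour flask gives 11.0% used and L at 9.09%.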